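**Plan**
- Cuts: first the C11–O(aryl) ether and the acetate. Then C8=CH2 goes back through an allylsilane to a C8 enol triflate, and the second C4 methyl plus the C3 oxygen go back to a C3=C4 methyl enol ether. Next C5–C6 is cut while C3–C8 is reconnected. Last, C3–C8 and C9–C10 of the resulting bicycle are cut (Diels–Alder).
- Enabling feature: ring B holds a carbonyl-level sp2 carbon (C8) joined through C7 and C6 to the quaternary fusion carbon C5. The C5/C10 fusion is cis with both methyl groups on one face, and C3 next to C4 is oxygenated. Read backwards, C8(=O)–C7–C6–C5–C4=C3(OR) is an oxy-Cope retron. Its 1,5-diene C6=C7–C8(OH)–C3–C4=C5 sits in a bicyclo[2.2.2]octene with C3 and C10 as bridgeheads.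
- Forward ring order: the arene gives the six carbons of ring A. The Diels–Alder reaction with a chiral butenolide builds the bicyclooctene plus a lactone whose two carbons become C7 and C11. The [3,3] shift closes ring B and releases ring A. The coumarin is attached late and the exocyclic alkene is unveiled last.
- Stereochemistry: the menthyloxy acetal of the butenolide fixes the absolute sense of C8, C9 and C10. The endo, cis-fused lactone ties C7 and C11 to the side of the C4=C5 bridge. C5 follows from the cage-enforced suprafacial shift, and C3 comes from a reagent-controlled ketone reduction.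

Key step: step 11

Remark: carbons carry drimane numbers throughout (C3 acetoxy carbon, C4 gem-dimethyl carbon, C5 and C10 fusion carbons, C8 methylene-bearing carbon, C9 bearing C11), β is the face of the C5 and C10 methyl groups, the target is (3S,5S,9S,10R), and (5R)-5-(l-menthyloxy)furan-2(5H)-one is taken as purchasable (otherwise made from furfural, oxygen and l-menthol).

**Step 1**
Reactants: 1 2,3-dimethylanisole
Product: 2 4-bromo-2,3-dimethylanisole
Conditions: NBS, MeCN, 0 °C → rt
Reagents that add atoms: N-bromosuccinimide, O=C1CCC(=O)N1Br
Why: Electrophilic aromatic bromination, in which the methoxy group directs NBS in acetonitrile to the free para position.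

**Step 2**
Reactants: 2 4-bromo-2,3-dimethylanisole
Product: 4 2,3,4-trimethylanisole, via aryllithium 3 (not isolated)
Conditions: n-BuLi, THF, −78 °C; MeI, −78 °C → rt
Reagents that add atoms: iodomethane, CI
Why: Bromine–lithium exchange followed by SN2 methylation of the aryllithium places the future C10 methyl group regiospecifically.

**Step 3**
Reactants: 4 2,3,4-trimethylanisole
Product: 5 1-methoxy-2,3,4-trimethylcyclohexa-1,4-diene
Conditions: Li, NH3(l), THF, t-BuOH, −78 → −33 °C
Reagents that add atoms: none
Why: Birch reduction with protonation ortho and meta to the methoxy group keeps the enol ether, and any regioisomeric dihydroanisole formed alongside converges in the next step.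

**Step 4**
Reactants: 5 1-methoxy-2,3,4-trimethylcyclohexa-1,4-diene
Product: 6 1-methoxy-2,3,4-trimethylcyclohexa-1,3-diene
Conditions: KOt-Bu (cat.), DMSO, rt
Reagents that add atoms: none
Why: Base-catalysed prototropic conjugation of a dihydroanisole through the pentadienyl anion should settle on the conjugated, fully substituted 1-methoxy-1,3-diene, and minor isomers are left behind by the cycloaddition.

**Step 5**
Reactants: 6 1-methoxy-2,3,4-trimethylcyclohexa-1,3-diene; 7 (5R)-5-[(1R,2S,5R)-menthyloxy]furan-2(5H)-one
Product: 8 endo adduct, a bicyclo[2.2.2]octene (bridgeheads C3–OMe and C10–Me, C4=C5 dimethyl alkene) with a cis-fused lactone acetal on the C8–C9 bridge, C7(=O) on C8 and (R)-C11H(O-menthyl) on C9 both syn to the C4=C5 bridge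
Conditions: toluene, BHT, K2CO3 (trace), 115 °C, sealed tube
Reagents that add atoms: none
Why: In this thermal normal-demand Diels–Alder reaction of a 1-alkoxydiene with a γ-alkoxybutenolide, the methoxy group puts the largest HOMO coefficient on C10, which bonds to the β carbon C9 (ortho rule, bonds C9–C10 and C3–C8), the lactone lies endo and so syn to the new C4=C5 bridge, and the diene adds anti to the menthyloxy group, which sets C3, C8, C9 and C10 absolutely.

**Step 6**
Reactants: 8 endo adduct
Product: 11 tricyclic γ-lactone (C7(=O)–O–C11H2 cis-fused on C8–C9 and syn to the C4=C5 bridge), via formyl carboxylate 9 (not isolated), via hydroxy carboxylate 10 (not isolated)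
Conditions: KOH, NaBH4, EtOH–H2O, 0 °C → rt; 2 M HCl
Reagents that add atoms: none
Why: Saponification of the acyloxy acetal frees menthol and the C11 aldehyde, borohydride reduces the aldehyde faster than C9 can enolise, and acidification relactonises the cis hydroxy acid, which is the usual reductive removal of this auxiliary and touches no stereocentre.

**Step 7**
Reactants: 11 tricyclic γ-lactone
Product: 13 α-hydroxy lactone (C8–OH syn to the C1–C2 bridge), via lactone enolate 12 (not isolated)
Conditions: KN(SiMe3)2, THF, −78 °C; 2-(phenylsulfonyl)-3-phenyloxaziridine, −78 °C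
Reagents that add atoms: 2-(phenylsulfonyl)-3-phenyloxaziridine, O=S(=O)(N1OC1c1ccccc1)c1ccccc1
Why: In this enolate hydroxylation with an N-sulfonyloxaziridine, the C3 methoxy group cannot be eliminated because that would need a bridgehead alkene, and oxygen can enter only from the face of the C1–C2 bridge since the five-membered lactone must stay cis-fused, so C7 remains on the C4=C5 side.

**Step 8**
Reactants: 13 α-hydroxy lactone
Product: 14 lactol (mixture of C7 anomers)
Conditions: i-Bu2AlH (2.5 equiv), CH2Cl2, −78 °C; aq potassium sodium tartrate
Reagents that add atoms: none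
Why: Partial reduction of a lactone to the lactol at low temperature, with the first equivalent of hydride consumed by the tertiary hydroxyl group.

**Step 9**
Reactants: 14 lactol
Product: 15 vinyl carbinol diol (vinyl on C8 and CH2OH on C9 both syn to the C4=C5 bridge, C8–OH syn to the C1–C2 bridge)
Conditions: Ph3PCH3Br, n-BuLi, THF, 0 °C → rt
Reagents that add atoms: methyltriphenylphosphonium bromide, C[P+](c1ccccc1)(c1ccccc1)c1ccccc1.[Br-]
Why: Wittig methylenation of the lactol through its open hydroxy aldehyde form turns C7 into the vinyl group and frees C11–OH without touching C8 or C9, and the lithium counter-ion keeps the tertiary alkoxide from rearranging prematurely.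

**Step 10**
Reactants: 15 vinyl carbinol diol
Product: 16 bridged vinyl carbinol with C11–OMOM (precursor of the key step)
Conditions: MOMCl, i-Pr2NEt, CH2Cl2, 0 °C → rt
Reagents that add atoms: chloromethyl methyl ether, COCCl
Why: Chemoselective O-alkylation under amine base reaches only the primary hydroxyl and leaves the hindered tertiary carbinol free, and the MOM group tolerates KH and zinc carbenoids yet is removed without extra effort in step 13.

**Step 11**
Reactants: 16 bridged vinyl carbinol with C11–OMOM
Product: 19 cis-fused bicyclic C8 enol triflate (C7=C8–OTf) of the decal-8-one with C3=C4 methyl enol ether, 5β- and 10β-methyl and 9β-CH2OMOM, via potassium alkoxide 17 (not isolated), via potassium enolate 18 (not isolated)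
Conditions: KH, 18-crown-6, THF, 0 → 40 °C; N-(5-chloro-2-pyridyl)bis(trifluoromethanesulfonimide), −78 °C
Reagents that add atoms: N-(5-chloro-2-pyridyl)bis(trifluoromethanesulfonimide), O=S(=O)(N(c1ccc(Cl)cn1)S(=O)(=O)C(F)(F)F)C(F)(F)F
Why: KH with the crown ether gives the dissociated alkoxide 17, whose C6=C7–C8(O−)–C3–C4=C5 array undergoes a concerted, charge-accelerated [3,3] shift through the boat-like six-centre geometry imposed by the cage, so that C6 bonds to C5 while the C3–C8 bridge bond breaks, leaving the C7=C8 enolate 18 and the C3=C4 methyl enol ether. The closest known reaction type is the anionic oxy-Cope rearrangement of 1-methoxy-2-vinylbicyclo[2.2.2]oct-5-en-2-ols to cis-fused octalones, including cases that create a methyl-bearing fusion carbon. Ring B (C5–C6–C7–C8–C9–C10) closes by this suprafacial sigmatropic C5–C6 bond formation, and ring A is the cyclohexene of the bicycle set free by the C3–C8 cleavage. The only new stereocentre, C5, is controlled by the cage, because the vinyl terminus can reach only the face of C5 that looks at the C8–C9 bridge, so the C5 and C10 methyl groups end cis while C9 and C10 are carried over unchanged. The step needs the vinyl group on the C4=C5 side, which the lactone origin of C7 and C11 guarantees, and it needs the enolate to stay at C7=C8, since migration to C9 would bring epimerisation or loss of the C11 alkoxy group. Aprotic conditions and O-sulfonylation at −78 °C freeze that regiochemistry as enol triflate 19, which also masks C8 through the following acidic and reductive steps.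

**Step 12**
Reactants: 19 C8 enol triflate with C3=C4 methyl enol ether
Product: 20 3,4-methano compound (cyclopropane CH2 bridging C3 and C4, drawn on the α face, 3-OMe and 4-Me then β)
Conditions: Et2Zn, CH2I2 (5 equiv each), CH2Cl2, 0 °C → rt
Reagents that add atoms: diiodomethane, ICI
Why: In this Simmons–Smith cyclopropanation (Et2Zn/CH2I2 variant) the electrophilic zinc carbenoid attacks the electron-rich, zinc-coordinating enol ether while the enol triflate is deactivated, and the face of attack does not matter because both cyclopropanes give the same ketone in step 13.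

**Step 13**
Reactants: 20 3,4-methano compound
Product: 21 4,4-dimethyl-3-ketone with free C11–OH and C8 enol triflate
Conditions: 3 M aq HCl, MeOH, 60 °C
Reagents that add atoms: water, O
Why: In this acid opening of a donor-substituted cyclopropane, protonation of the unsubstituted CH2 cleaves its bond to C3, hydrolysis of the oxocarbenium ion gives the 3-ketone with the second methyl on C4, and the same medium hydrolyses the MOM acetal while the acid-stable enol triflate keeps C9 from enolising.

**Step 14**
Reactants: 21 4,4-dimethyl-3-ketone
Product: 22 3β-alcohol (3S) with free C11–OH and C8 enol triflate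
Conditions: (R)-2-methyl-CBS-oxazaborolidine (0.5 equiv), BH3·SMe2 (3 equiv), THF, −10 → 0 °C; MeOH
Reagents that add atoms: none
Why: A Corey–Bakshi–Shibata reduction is chosen because both ketone faces are encumbered (4β and 5β methyl groups on one, the folded ring B on the other), so the (R)-catalyst, which distinguishes quaternary C4 from the C2 methylene, is relied on to deliver hydride to the α face and set 3S.

**Step 15**
Reactants: 22 3β-alcohol
Product: 23 allylsilane diol (C7=C8–CH2SiMe3)
Conditions: Me3SiCH2MgCl (5 equiv), Pd(PPh3)4 (5 mol %), THF, rt → 45 °C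
Reagents that add atoms: (trimethylsilyl)methylmagnesium chloride, C[Si](C)(C)C[Mg]Cl
Why: Kumada coupling of an enol triflate under zerovalent palladium catalysis is a standard route to allylsilanes, and the two hydroxyl groups only consume extra Grignard reagent.

**Step 16**
Reactants: 23 allylsilane diol; 24 umbelliferone
Product: 25 C11 umbelliferyl ether with free 3β-OH
Conditions: PPh3, DIAD, THF, 0 → 40 °C
Reagents that add atoms: none
Why: In this Mitsunobu etherification the acidic 7-hydroxycoumarin displaces the activated primary C11 oxygen at a non-stereogenic carbon, and the neopentyl-type secondary 3β-hydroxyl is too hindered to compete.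

**Step 17**
Reactants: 25 C11 umbelliferyl ether
Product: 26 3β-acetate of the allylsilane
Conditions: Ac2O, DMAP, pyridine, rt
Reagents that add atoms: acetic anhydride, CC(=O)OC(C)=O
Why: DMAP-catalysed O-acylation of the remaining secondary alcohol proceeds with retention at C3.

**Step 18**
Reactants: 26 3β-acetate of the allylsilane
Product: 27 target
Conditions: CF3CO2H (2 equiv), CH2Cl2, −20 °C; aq NaHCO3
Reagents that add atoms: none
Why: In this protodesilylation of an allylsilane (SE2′), protonation at C7 gives the β-silyl-stabilised C8 cation, which loses silicon to place the alkene exocyclic, and since the allylsilane is far more nucleophilic than the alkene formed, a short cold exposure should avoid migration into the ring.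

**Compound list**
1 | 2,3-dimethylanisole | COc1cccc(C)c1C | starting material
2 | 4-bromo-2,3-dimethylanisole | COc1ccc(Br)c(C)c1C | intermediate
3 | (4-methoxy-2,3-dimethylphenyl)lithium | [Li]c1ccc(OC)c(C)c1C | intermediate
4 | 2,3,4-trimethylanisole | COc1ccc(C)c(C)c1C | intermediate
5 | 1-methoxy-2,3,4-trimethylcyclohexa-1,4-diene (racemic at the sp3 methine, erased in step 4) | COC1=C(C)C(C)C(C)=CC1 | intermediate
6 | 1-methoxy-2,3,4-trimethylcyclohexa-1,3-diene | COC1=C(C)C(C)=C(C)CC1 | intermediate
7 | (5R)-5-[(1R,2S,5R)-menthyloxy]furan-2(5H)-one | O=C1C=C[C@H](O[C@@H]2C[C@H](C)CC[C@H]2C(C)C)O1 | starting material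
8 | endo Diels–Alder adduct, lactone acetal syn to the C4=C5 bridge, C11 (R) | O=C1O[C@@H](O[C@@H]4C[C@H](C)CC[C@H]4C(C)C)[C@H]2[C@@H]1[C@]3(OC)CC[C@@]2(C)C(C)=C3C | intermediate
9 | potassium carboxylate (C7) with C11 aldehyde, both syn to the C4=C5 bridge | [K+].[O-]C(=O)[C@@H]1[C@H](C=O)[C@@]2(C)CC[C@]1(OC)C(C)=C2C | intermediate
10 | potassium carboxylate (C7) with C11 hydroxymethyl | [K+].[O-]C(=O)[C@@H]1[C@H](CO)[C@@]2(C)CC[C@]1(OC)C(C)=C2C | intermediate
11 | tricyclic γ-lactone, cis-fused on C8–C9, syn to the C4=C5 bridge | O=C1OC[C@H]2[C@@H]1[C@]3(OC)CC[C@@]2(C)C(C)=C3C | intermediate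
12 | potassium enolate of lactone 11 (C7=C8) | [K+].[O-]C1=C2[C@]3(OC)CC[C@@](C)(C(C)=C3C)[C@H]2CO1 | intermediate
13 | α-hydroxy lactone, C8–OH syn to the C1–C2 bridge | O=C1OC[C@H]2[C@]1(O)[C@]3(OC)CC[C@@]2(C)C(C)=C3C | intermediate
14 | lactol (C7 anomers) | OC1OC[C@H]2[C@]1(O)[C@]3(OC)CC[C@@]2(C)C(C)=C3C | intermediate
15 | bridged vinyl carbinol with free C11–OH | C=C[C@@]1(O)[C@]2(OC)CC[C@@](C)(C(C)=C2C)[C@H]1CO | intermediate
16 | bridged vinyl carbinol, C11–OMOM (key-step precursor) | C=C[C@@]1(O)[C@]2(OC)CC[C@@](C)(C(C)=C2C)[C@H]1COCOC | intermediate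
17 | potassium alkoxide of 16 | [K+].C=C[C@@]1([O-])[C@]2(OC)CC[C@@](C)(C(C)=C2C)[C@H]1COCOC | intermediate
18 | potassium C7=C8 enolate of the cis-decal-8-one, C3=C4 methyl enol ether | [K+].[O-]C1=CC[C@]2(C)C(C)=C(OC)CC[C@]2(C)[C@H]1COCOC | intermediate
19 | C8 enol triflate of the cis-decal-8-one, C3=C4 methyl enol ether, 5β,10β-dimethyl, 9β-CH2OMOM (key-step product) | O=S(=O)(OC1=CC[C@]2(C)C(C)=C(OC)CC[C@]2(C)[C@H]1COCOC)C(F)(F)F | intermediate
20 | 3α,4α-methano-3β-methoxy-4β-methyl compound (α adduct drawn) | O=S(=O)(OC1=CC[C@]2(C)[C@]3(C)C[C@]3(OC)CC[C@]2(C)[C@H]1COCOC)C(F)(F)F | intermediate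
21 | 4,4-dimethyl-3-ketone, C11–OH, C8 enol triflate | O=S(=O)(OC1=CC[C@]2(C)C(C)(C)C(=O)CC[C@]2(C)[C@H]1CO)C(F)(F)F | intermediate
22 | 3β-alcohol, C11–OH, C8 enol triflate | O=S(=O)(OC1=CC[C@]2(C)C(C)(C)[C@@H](O)CC[C@]2(C)[C@H]1CO)C(F)(F)F | intermediate
23 | allylsilane diol | C[Si](C)(C)CC1=CC[C@]2(C)C(C)(C)[C@@H](O)CC[C@]2(C)[C@H]1CO | intermediate
24 | umbelliferone (7-hydroxycoumarin) | Oc1ccc2ccc(=O)oc2c1 | starting material
25 | allylsilane, C11 umbelliferyl ether, 3β-OH | C[Si](C)(C)CC1=CC[C@]2(C)C(C)(C)[C@@H](O)CC[C@]2(C)[C@H]1COc1ccc2ccc(=O)oc2c1 | intermediate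
26 | allylsilane, C11 umbelliferyl ether, 3β-OAc | C[Si](C)(C)CC1=CC[C@]2(C)C(C)(C)[C@@H](OC(C)=O)CC[C@]2(C)[C@H]1COc1ccc2ccc(=O)oc2c1 | intermediate
27 | target | C=C1CC[C@]2(C)C(C)(C)[C@@H](OC(C)=O)CC[C@]2(C)[C@H]1COc1ccc2ccc(=O)oc2c1 | target

Total step count: 18. Longest linear sequence: 18 steps, from 2,3-dimethylanisole.

**Steps most likely to fail**

Step 5. The cycloaddition may be too slow, because both diene termini are fully substituted and the butenolide is only a moderate dienophile, so aromatisation or isomerisation of the diene could take over.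

Step 12. The zinc carbenoid may not reach the tetrasubstituted C3=C4 bond next to quaternary C5, or zinc salts may hydrolyse the enol ether before cyclopropanation.
- The fallback sets out from 19 and rejoins at 21. It replaces carbene transfer by regiodefined enolate alkylation.
- Oxalic acid in wet THF hydrolyses 19 to 4-methyl-3-ketone F1.
- Me3SiCl and Et3N in hot DMF give the more substituted silyl enol ether F2.
- Benzyltrimethylammonium fluoride with MeI alkylates C4 to give 4,4-dimethyl ketone F3.
- Methanolic HCl removes the MOM group and gives 21.

Step 14. Facial selectivity may be poor or the reduction sluggish, because the catalyst–borane complex must approach the concave α face.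
- The fallback goes from 21 directly to 22 by electron transfer instead of hydride delivery, using SmI2 (divalent samarium) with H2O and Et3N in THF.
- Protonation of the ketyl-derived carbanion follows product stability and should give the equatorial alcohol.
- That alcohol is 3β-OH in the conformer that keeps C4 equatorial on ring B and C11 pseudoaxial beside the triflate.
- No new compound is made.

**Further compounds**
F1 | step 12 | 4-methyl-3-ketone with C8 enol triflate and C11–OMOM (C4 epimers) | O=S(=O)(OC1=CC[C@]2(C)C(C)C(=O)CC[C@]2(C)[C@H]1COCOC)C(F)(F)F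
F2 | step 12 | C3=C4 trimethylsilyl enol ether of F1 | O=S(=O)(OC1=CC[C@]2(C)C(C)=C(O[Si](C)(C)C)CC[C@]2(C)[C@H]1COCOC)C(F)(F)F
F3 | step 12 | 4,4-dimethyl-3-ketone with C8 enol triflate and C11–OMOM | O=S(=O)(OC1=CC[C@]2(C)C(C)(C)C(=O)CC[C@]2(C)[C@H]1COCOC)C(F)(F)F
F0 | step 14 | none | none
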